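**Retrosynthetic overview**

- The target has two fully substituted hydroxy-para-benzoquinones, ring A (5-hydroxy-2-methoxy-3-methyl) and ring B (2,5-dihydroxy-3-methyl), joined by an unbranched tether of thirteen methylenes, C1' on ring A to C13' on ring B; it has no stereocentre.
- Because the tether is odd, its central methylene C7' lies six CH2 groups from each ring. Cutting C6'–C7' and C7'–C8' leaves a one-carbon linchpin (C2 of 1,3-dithiane, used twice as a nucleophile) and two 6-arylhexyl bromides.
- Both bromides come from 3,5-dihydroxy-4-methylbenzoic acid (Bn/Me ethers for ring A, Bn/Bn for ring B) by Wittig extension with one batch of the ylide from 5-bromopentan-1-ol, diimide saturation and Appel bromination.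
- No ring is formed in the route; both carbocycles come from the benzoic acid. After desulfurisation and debenzylation, rings A and B are oxidised together: Teuber oxidation, Thiele–Winter acetoxylation, then deacetylation and air oxidation.

Key step: step 17

Remark: the target is treated as the drawn hydroxy-para-quinone tautomers (the two para-quinone tautomers of ring B are degenerate); ring A is the methoxy ring and C1' is the tether carbon attached to it.

**Route**

Step 1
Reactants: 1 3,5-dihydroxy-4-methylbenzoic acid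
Product: 2 methyl 3,5-dihydroxy-4-methylbenzoate
Conditions: MeOH, H2SO4 (cat.), reflux
Reagents that add atoms: methanol, CO
Why: Fischer esterification masks the acid so that only the two phenols are alkylated in the next steps.

Step 2
Reactants: 2 methyl 3,5-dihydroxy-4-methylbenzoate
Product: 3 methyl 3-(benzyloxy)-5-hydroxy-4-methylbenzoate
Conditions: BnBr (1.0 equiv), K2CO3 (1.0 equiv), acetone, reflux; chromatography
Reagents that add atoms: benzyl bromide, BrCc1ccccc1
Why: Williamson O-alkylation with one equivalent of halide should give the mono-ether statistically, separable from recovered diol (recycled) and from the bis(benzyl) ether, which is the compound that step 11 makes on purpose.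

Step 3
Reactants: 3 methyl 3-(benzyloxy)-5-hydroxy-4-methylbenzoate
Product: 4 methyl 3-(benzyloxy)-5-methoxy-4-methylbenzoate
Conditions: MeI, K2CO3, DMF, rt
Reagents that add atoms: iodomethane, CI
Why: Williamson methylation of the remaining phenol installs the methyl ether that ring A keeps to the end.

Step 4
Reactants: 4 methyl 3-(benzyloxy)-5-methoxy-4-methylbenzoate
Product: 5 [3-(benzyloxy)-5-methoxy-4-methylphenyl]methanol
Conditions: LiAlH4, THF, 0 °C to rt; aqueous work-up
Reagents that add atoms: none
Why: Hydride reduction of the ester to the benzylic alcohol leaves aryl ethers untouched.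

Step 5
Reactants: 5 [3-(benzyloxy)-5-methoxy-4-methylphenyl]methanol
Product: 6 3-(benzyloxy)-5-methoxy-4-methylbenzaldehyde
Conditions: activated MnO2, CH2Cl2, rt
Reagents that add atoms: none
Why: MnO2 oxidises benzylic alcohols selectively and stops at the aldehyde.

Step 6
Reactants: 7 5-bromopentan-1-ol
Product: 8 (5-hydroxypentyl)triphenylphosphonium bromide
Conditions: PPh3, MeCN, reflux
Reagents that add atoms: triphenylphosphine, c1ccc(cc1)P(c1ccccc1)c1ccccc1
Why: SN2 quaternisation of triphenylphosphine by the primary bromide under neutral conditions, where the free hydroxyl does not cyclise onto the halide.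

Step 7
Reactants: 8 (5-hydroxypentyl)triphenylphosphonium bromide
Product: 9 sodium 5-(triphenylphosphoranylidene)pentan-1-olate (alkoxide ylide), prepared as one THF solution under Ar and divided at once between steps 8 and 14
Conditions: NaN(SiMe3)2 (2.0 equiv), THF, 0 °C, Ar
Reagents that add atoms: sodium bis(trimethylsilyl)amide, C[Si](C)(C)[N-][Si](C)(C)C.[Na+]
Why: Double deprotonation of the phosphonium salt (the first stage of a Wittig olefination), in which one equivalent of the amide base takes the hydroxyl proton and the second the CH next to phosphorus, should give the unstabilised alkoxide ylide as a single batch that serves both aldehydes.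

Step 8
Reactants: 6 3-(benzyloxy)-5-methoxy-4-methylbenzaldehyde; 9 sodium 5-(triphenylphosphoranylidene)pentan-1-olate
Product: 10 (5Z)-6-[3-(benzyloxy)-5-methoxy-4-methylphenyl]hex-5-en-1-ol (Z expected as major isomer, E isomer carried along)
Conditions: 9 (THF solution from step 7), then 6, −78 °C to rt; H2O
Reagents that add atoms: none
Why: Wittig olefination with the unstabilised alkoxide ylide forms C1'–C2' as an alkene whose geometry is irrelevant because it is saturated in step 9.

Step 9
Reactants: 10 (5Z)-6-[3-(benzyloxy)-5-methoxy-4-methylphenyl]hex-5-en-1-ol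
Product: 11 6-[3-(benzyloxy)-5-methoxy-4-methylphenyl]hexan-1-ol
Conditions: TsNHNH2, NaOAc, DME–H2O, reflux
Reagents that add atoms: none
Why: Diimide generated in the flask transfers H2 to the C=C by concerted syn addition and, unlike H2 over palladium, should not touch the aryl benzyl ether.

Step 10
Reactants: 11 6-[3-(benzyloxy)-5-methoxy-4-methylphenyl]hexan-1-ol
Product: 12 1-(benzyloxy)-5-(6-bromohexyl)-3-methoxy-2-methylbenzene
Conditions: CBr4, PPh3, CH2Cl2, 0 °C to rt
Reagents that add atoms: carbon tetrabromide, BrC(Br)(Br)Br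
Why: Appel bromination converts the primary alcohol to the bromide under neutral conditions by SN2 displacement of the oxyphosphonium group.

Step 11
Reactants: 2 methyl 3,5-dihydroxy-4-methylbenzoate
Product: 13 methyl 3,5-bis(benzyloxy)-4-methylbenzoate
Conditions: BnBr (2.4 equiv), K2CO3, DMF, 60 °C
Reagents that add atoms: benzyl bromide, BrCc1ccccc1
Why: Exhaustive Williamson benzylation of both phenols gives the ring B protecting pattern, removable later in one hydrogenolysis.

Step 12
Reactants: 13 methyl 3,5-bis(benzyloxy)-4-methylbenzoate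
Product: 14 [3,5-bis(benzyloxy)-4-methylphenyl]methanol
Conditions: LiAlH4, THF, 0 °C to rt; aqueous work-up
Reagents that add atoms: none
Why: Hydride reduction of the ester to the benzylic alcohol, as in step 4.

Step 13
Reactants: 14 [3,5-bis(benzyloxy)-4-methylphenyl]methanol
Product: 15 3,5-bis(benzyloxy)-4-methylbenzaldehyde
Conditions: activated MnO2, CH2Cl2, rt
Reagents that add atoms: none
Why: Selective benzylic oxidation to the aldehyde, as in step 5.

Step 14
Reactants: 15 3,5-bis(benzyloxy)-4-methylbenzaldehyde; 9 sodium 5-(triphenylphosphoranylidene)pentan-1-olate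
Product: 16 (5Z)-6-[3,5-bis(benzyloxy)-4-methylphenyl]hex-5-en-1-ol (Z expected as major isomer, E isomer carried along)
Conditions: 9 (THF solution from step 7), then 15, −78 °C to rt; H2O
Reagents that add atoms: none
Why: Wittig olefination as in step 8 forms C13'–C12' with a geometry that does not matter.

Step 15
Reactants: 16 (5Z)-6-[3,5-bis(benzyloxy)-4-methylphenyl]hex-5-en-1-ol
Product: 17 6-[3,5-bis(benzyloxy)-4-methylphenyl]hexan-1-ol
Conditions: TsNHNH2, NaOAc, DME–H2O, reflux
Reagents that add atoms: none
Why: Diimide reduction saturates the alkene while both benzyl ethers should survive, as in step 9.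

Step 16
Reactants: 17 6-[3,5-bis(benzyloxy)-4-methylphenyl]hexan-1-ol
Product: 18 1,3-bis(benzyloxy)-5-(6-bromohexyl)-2-methylbenzene
Conditions: CBr4, PPh3, CH2Cl2, 0 °C to rt
Reagents that add atoms: carbon tetrabromide, BrC(Br)(Br)Br
Why: Appel bromination of the primary alcohol, as in step 10.

Step 17
Reactants: 19 1,3-dithiane; 12 1-(benzyloxy)-5-(6-bromohexyl)-3-methoxy-2-methylbenzene; 18 1,3-bis(benzyloxy)-5-(6-bromohexyl)-2-methylbenzene
Product: 23 2-{6-[3-(benzyloxy)-5-methoxy-4-methylphenyl]hexyl}-2-{6-[3,5-bis(benzyloxy)-4-methylphenyl]hexyl}-1,3-dithiane, via 2-lithio-1,3-dithiane 20 (not isolated), via monoalkyl dithiane 21 (not isolated), via lithiated monoalkyl dithiane 22 (not isolated)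
Conditions: 19, n-BuLi (1.0 equiv, titrated), THF, −30 °C; 12 (0.95 equiv), −78 to 0 °C; n-BuLi (0.95 equiv), −25 °C; 18 (0.95 equiv), −78 °C to rt
Reagents that add atoms: none
Why: n-BuLi removes the C2 proton of 1,3-dithiane (anion stabilised by both sulfur atoms) and the 2-lithio species 20 displaces bromide from primary bromide 12 by SN2 to form C6'–C7'; a second deprotonation of 21 gives the tertiary carbanion 22, which displaces bromide from 18 to form C7'–C8'. The closest known reaction type is the Corey–Seebach polarity-reversed dialkylation of 1,3-dithiane with two primary halides. No ring of the target closes and no stereocentre arises, since C7' carries the two sulfur atoms of one ring and two achiral chains. The selectivity needed is unsymmetrical over symmetrical dialkylation, and it is secured by order of addition: 12 is consumed by a slight excess of 20 before the second charge of base, so that essentially only 21 is lithiated when 18 arrives. Both electrophiles are unhindered primary bromides remote from the arenes, the benzyl and methyl ethers should be inert to the sulfur-stabilised anions at low temperature, and the exactly titrated base keeps free alkyllithium away from the aryl benzyl ethers and from the halides.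

Step 18
Reactants: 23 2-{6-[3-(benzyloxy)-5-methoxy-4-methylphenyl]hexyl}-2-{6-[3,5-bis(benzyloxy)-4-methylphenyl]hexyl}-1,3-dithiane
Product: 24 1-(benzyloxy)-5-{13-[3,5-bis(benzyloxy)-4-methylphenyl]tridecyl}-3-methoxy-2-methylbenzene
Conditions: Raney Ni (W-2), EtOH, reflux
Reagents that add atoms: none
Why: Mozingo-type reductive desulfurisation cleaves both C–S bonds and turns C7' into a plain methylene; any benzyl ether lost here is harmless because step 19 removes all three.

Step 19
Reactants: 24 1-(benzyloxy)-5-{13-[3,5-bis(benzyloxy)-4-methylphenyl]tridecyl}-3-methoxy-2-methylbenzene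
Product: 25 5-[13-(3-hydroxy-5-methoxy-4-methylphenyl)tridecyl]-2-methylbenzene-1,3-diol
Conditions: H2 (1 atm), 10% Pd/C, EtOAc–EtOH, rt
Reagents that add atoms: none
Why: Hydrogenolysis of the three benzyl ethers over palladium on carbon, done after sulfur removal so the catalyst is not poisoned, frees the three phenols while the methyl ether stays.

Step 20
Reactants: 25 5-[13-(3-hydroxy-5-methoxy-4-methylphenyl)tridecyl]-2-methylbenzene-1,3-diol
Product: 26 2-hydroxy-6-[13-(5-methoxy-4-methyl-3,6-dioxocyclohexa-1,4-dien-1-yl)tridecyl]-3-methylcyclohexa-2,5-diene-1,4-dione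
Conditions: (KSO3)2NO (4.4 equiv), KH2PO4, H2O–acetone, rt
Reagents that add atoms: potassium nitrosodisulfonate, [K+].[K+].[O]N(S(=O)(=O)[O-])S(=O)(=O)[O-]
Why: Teuber oxidation, in which each phenoxyl radical is trapped at its free para CH by a second nitroxide and collapses to the para-quinone, should give the methoxyquinone from ring A and the hydroxyquinone from the resorcinol ring B.

Step 21
Reactants: 26 2-hydroxy-6-[13-(5-methoxy-4-methyl-3,6-dioxocyclohexa-1,4-dien-1-yl)tridecyl]-3-methylcyclohexa-2,5-diene-1,4-dione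
Product: 28 1,4,5-triacetoxy-2-methoxy-3-methyl-6-[13-(2,3,5,6-tetraacetoxy-4-methylphenyl)tridecyl]benzene, via ring B acetoxyquinone 27 (not isolated)
Conditions: Ac2O, H2SO4 (cat.), 0 °C to rt
Reagents that add atoms: acetic anhydride, CC(=O)OC(C)=O
Why: Thiele–Winter acetoxylation, after O-acetylation of the ring B hydroxyl, adds acetate to the acid-activated quinone at the single free CH of each ring (no regiochemical choice) and the resulting hydroquinones are acetylated in the same flask.

Step 22
Reactants: 28 1,4,5-triacetoxy-2-methoxy-3-methyl-6-[13-(2,3,5,6-tetraacetoxy-4-methylphenyl)tridecyl]benzene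
Product: 30 2-hydroxy-5-methoxy-6-methyl-3-[13-(2,5-dihydroxy-4-methyl-3,6-dioxocyclohexa-1,4-dien-1-yl)tridecyl]cyclohexa-2,5-diene-1,4-dione (CNP0107579.0), via heptahydroxy compound 29 (not isolated)
Conditions: K2CO3 (excess), degassed MeOH, Ar, rt; then O2 (air), rt; then 1 M HCl
Reagents that add atoms: none
Why: Carbonate-mediated methanolysis should remove all seven aryl acetates and the electron-rich polyhydroxybenzene rings of 29 are then autoxidised by O2 to the hydroxy-para-quinones, while methoxide exchange at the vinylogous ester of ring A is degenerate so the methyl ether is kept.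

**Compound list**

1 | 3,5-dihydroxy-4-methylbenzoic acid | Cc1c(O)cc(C(=O)O)cc1O | starting material
2 | methyl 3,5-dihydroxy-4-methylbenzoate | COC(=O)c1cc(O)c(C)c(O)c1 | intermediate
3 | methyl 3-(benzyloxy)-5-hydroxy-4-methylbenzoate | COC(=O)c1cc(O)c(C)c(OCc2ccccc2)c1 | intermediate
4 | methyl 3-(benzyloxy)-5-methoxy-4-methylbenzoate | COC(=O)c1cc(OC)c(C)c(OCc2ccccc2)c1 | intermediate
5 | [3-(benzyloxy)-5-methoxy-4-methylphenyl]methanol | COc1cc(CO)cc(OCc2ccccc2)c1C | intermediate
6 | 3-(benzyloxy)-5-methoxy-4-methylbenzaldehyde | COc1cc(C=O)cc(OCc2ccccc2)c1C | intermediate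
7 | 5-bromopentan-1-ol | OCCCCCBr | starting material
8 | (5-hydroxypentyl)triphenylphosphonium bromide | [Br-].OCCCCC[P+](c1ccccc1)(c1ccccc1)c1ccccc1 | intermediate
9 | sodium 5-(triphenylphosphoranylidene)pentan-1-olate (alkoxide ylide, handled as its THF solution) | [Na+].[O-]CCCCC=P(c1ccccc1)(c1ccccc1)c1ccccc1 | intermediate
10 | (5Z)-6-[3-(benzyloxy)-5-methoxy-4-methylphenyl]hex-5-en-1-ol | COc1cc(/C=C\CCCCO)cc(OCc2ccccc2)c1C | intermediate
11 | 6-[3-(benzyloxy)-5-methoxy-4-methylphenyl]hexan-1-ol | COc1cc(CCCCCCO)cc(OCc2ccccc2)c1C | intermediate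
12 | 1-(benzyloxy)-5-(6-bromohexyl)-3-methoxy-2-methylbenzene | COc1cc(CCCCCCBr)cc(OCc2ccccc2)c1C | intermediate
13 | methyl 3,5-bis(benzyloxy)-4-methylbenzoate | COC(=O)c1cc(OCc2ccccc2)c(C)c(OCc2ccccc2)c1 | intermediate
14 | [3,5-bis(benzyloxy)-4-methylphenyl]methanol | Cc1c(OCc2ccccc2)cc(CO)cc1OCc1ccccc1 | intermediate
15 | 3,5-bis(benzyloxy)-4-methylbenzaldehyde | Cc1c(OCc2ccccc2)cc(C=O)cc1OCc1ccccc1 | intermediate
16 | (5Z)-6-[3,5-bis(benzyloxy)-4-methylphenyl]hex-5-en-1-ol | Cc1c(OCc2ccccc2)cc(/C=C\CCCCO)cc1OCc1ccccc1 | intermediate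
17 | 6-[3,5-bis(benzyloxy)-4-methylphenyl]hexan-1-ol | Cc1c(OCc2ccccc2)cc(CCCCCCO)cc1OCc1ccccc1 | intermediate
18 | 1,3-bis(benzyloxy)-5-(6-bromohexyl)-2-methylbenzene | Cc1c(OCc2ccccc2)cc(CCCCCCBr)cc1OCc1ccccc1 | intermediate
19 | 1,3-dithiane | C1CSCSC1 | starting material
20 | 2-lithio-1,3-dithiane | [Li]C1SCCCS1 | intermediate (not isolated)
21 | 2-{6-[3-(benzyloxy)-5-methoxy-4-methylphenyl]hexyl}-1,3-dithiane | COc1cc(CCCCCCC2SCCCS2)cc(OCc2ccccc2)c1C | intermediate (not isolated)
22 | 2-lithio-2-{6-[3-(benzyloxy)-5-methoxy-4-methylphenyl]hexyl}-1,3-dithiane | COc1cc(CCCCCCC2([Li])SCCCS2)cc(OCc2ccccc2)c1C | intermediate (not isolated)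
23 | 2-{6-[3-(benzyloxy)-5-methoxy-4-methylphenyl]hexyl}-2-{6-[3,5-bis(benzyloxy)-4-methylphenyl]hexyl}-1,3-dithiane | COc1cc(CCCCCCC2(CCCCCCc3cc(OCc4ccccc4)c(C)c(OCc4ccccc4)c3)SCCCS2)cc(OCc2ccccc2)c1C | intermediate
24 | 1-(benzyloxy)-5-{13-[3,5-bis(benzyloxy)-4-methylphenyl]tridecyl}-3-methoxy-2-methylbenzene | COc1cc(CCCCCCCCCCCCCc2cc(OCc3ccccc3)c(C)c(OCc3ccccc3)c2)cc(OCc2ccccc2)c1C | intermediate
25 | 5-[13-(3-hydroxy-5-methoxy-4-methylphenyl)tridecyl]-2-methylbenzene-1,3-diol | COc1cc(CCCCCCCCCCCCCc2cc(O)c(C)c(O)c2)cc(O)c1C | intermediate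
26 | 2-hydroxy-6-[13-(5-methoxy-4-methyl-3,6-dioxocyclohexa-1,4-dien-1-yl)tridecyl]-3-methylcyclohexa-2,5-diene-1,4-dione | COC1=C(C)C(=O)C=C(CCCCCCCCCCCCCC2=CC(=O)C(C)=C(O)C2=O)C1=O | intermediate
27 | 5-[13-(5-methoxy-4-methyl-3,6-dioxocyclohexa-1,4-dien-1-yl)tridecyl]-2-methyl-3,6-dioxocyclohexa-1,4-dien-1-yl acetate | COC1=C(C)C(=O)C=C(CCCCCCCCCCCCCC2=CC(=O)C(C)=C(OC(C)=O)C2=O)C1=O | intermediate (not isolated)
28 | 1,4,5-triacetoxy-2-methoxy-3-methyl-6-[13-(2,3,5,6-tetraacetoxy-4-methylphenyl)tridecyl]benzene | COc1c(C)c(OC(C)=O)c(OC(C)=O)c(CCCCCCCCCCCCCc2c(OC(C)=O)c(OC(C)=O)c(C)c(OC(C)=O)c2OC(C)=O)c1OC(C)=O | intermediate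
29 | 5-methoxy-6-methyl-3-[13-(2,3,5,6-tetrahydroxy-4-methylphenyl)tridecyl]benzene-1,2,4-triol | COc1c(C)c(O)c(O)c(CCCCCCCCCCCCCc2c(O)c(O)c(C)c(O)c2O)c1O | intermediate (not isolated)
30 | 2-hydroxy-5-methoxy-6-methyl-3-[13-(2,5-dihydroxy-4-methyl-3,6-dioxocyclohexa-1,4-dien-1-yl)tridecyl]cyclohexa-2,5-diene-1,4-dione | COC1=C(C)C(=O)C(O)=C(CCCCCCCCCCCCCC2=C(O)C(=O)C(C)=C(O)C2=O)C1=O | target

**Step count**

Total: 22 steps. Longest linear sequence: 14 steps (1, 2, 3, 4, 5, 8, 9, 10, 17, 18, 19, 20, 21, 22).

**Steps most likely to fail**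

Step 17. The first alkylation may be incomplete or the second lithiation of the 2-alkyl dithiane slow, so that symmetrical dialkylation, recovered monoalkyl dithiane or attack of free n-BuLi on the second bromide erodes the unsymmetrical union. The fallback replaces the dithiane by another one-carbon linchpin that is alkylated in two separate, isolated stages. It sets out from 12 and 18. Tosylmethyl isocyanide is monoalkylated with 12 under phase transfer (40% aqueous NaOH, Bu4NI, CH2Cl2) to 1-(benzyloxy)-5-[7-isocyano-7-(4-methylbenzenesulfonyl)heptyl]-3-methoxy-2-methylbenzene F1. F1 is alkylated with 18 (NaH, DMSO–Et2O) to the dialkylated isocyanide 1-(benzyloxy)-5-{13-[3,5-bis(benzyloxy)-4-methylphenyl]-7-isocyano-7-(4-methylbenzenesulfonyl)tridecyl}-3-methoxy-2-methylbenzene F2. Acid hydrolysis (conc. HCl, Et2O–CH2Cl2, rt) then gives 1-[3-(benzyloxy)-5-methoxy-4-methylphenyl]-13-[3,5-bis(benzyloxy)-4-methylphenyl]tridecan-7-one F3. Thioketalisation of F3 with propane-1,3-dithiol and BF3·OEt2 in CH2Cl2 returns to the route at 23.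

Step 21. Acid-catalysed acetate addition may be slow on the donor-substituted ring A quinone, and acetylation of the two rings may be incomplete or accompanied by decomposition in the strongly acidic medium. The fallback introduces the last oxygen of each ring by halogenation and substitution and sets out from 26. Bromine in AcOH followed by NaOAc should give, by addition and loss of HBr at the one free position of each quinone, 3-bromo-2-[13-(2-bromo-5-methoxy-4-methyl-3,6-dioxocyclohexa-1,4-dien-1-yl)tridecyl]-6-hydroxy-5-methylcyclohexa-2,5-diene-1,4-dione F4. Displacement of both vinylic bromides by hydroxide (KOH, aqueous dioxane, rt, then dilute HCl) returns to the route at 30. Methanol is avoided in this hydrolysis so that no second methyl ether can form.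

Step 20. One-electron oxidation of the unprotected resorcinol ring B may run on to oxidative coupling or degradation, one ring may be oxidised incompletely, and the free hydroxyquinone with an open ring position may not survive isolation. The fallback bypasses quinone formation by radical oxidation (and with it step 21) by making all four new C–O bonds through C–C bonds, and sets out from 25. Fourfold Duff formylation (hexamethylenetetramine, CF3CO2H, reflux, then aqueous HCl) at the four free ring positions, each ortho or para to a hydroxyl, should give 4-hydroxy-2-[13-(2,6-diformyl-3,5-dihydroxy-4-methylphenyl)tridecyl]-6-methoxy-5-methylbenzene-1,3-dicarbaldehyde F5. Dakin oxidation of F5 (H2O2, aqueous NaOH, under Ar) with hydrolysis of the aryl formates returns to the route at 29, which is oxidised in air and acidified as in step 22 to give 30.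

**Further compounds**

F1 | step 17 | 1-(benzyloxy)-5-[7-isocyano-7-(4-methylbenzenesulfonyl)heptyl]-3-methoxy-2-methylbenzene | COc1cc(CCCCCCC([N+]#[C-])S(=O)(=O)c2ccc(C)cc2)cc(OCc2ccccc2)c1C
F2 | step 17 | 1-(benzyloxy)-5-{13-[3,5-bis(benzyloxy)-4-methylphenyl]-7-isocyano-7-(4-methylbenzenesulfonyl)tridecyl}-3-methoxy-2-methylbenzene | COc1cc(CCCCCCC(CCCCCCc2cc(OCc3ccccc3)c(C)c(OCc3ccccc3)c2)([N+]#[C-])S(=O)(=O)c2ccc(C)cc2)cc(OCc2ccccc2)c1C
F3 | step 17 | 1-[3-(benzyloxy)-5-methoxy-4-methylphenyl]-13-[3,5-bis(benzyloxy)-4-methylphenyl]tridecan-7-one | COc1cc(CCCCCCC(=O)CCCCCCc2cc(OCc3ccccc3)c(C)c(OCc3ccccc3)c2)cc(OCc2ccccc2)c1C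
F4 | step 21 | 3-bromo-2-[13-(2-bromo-5-methoxy-4-methyl-3,6-dioxocyclohexa-1,4-dien-1-yl)tridecyl]-6-hydroxy-5-methylcyclohexa-2,5-diene-1,4-dione | COC1=C(C)C(=O)C(Br)=C(CCCCCCCCCCCCCC2=C(Br)C(=O)C(C)=C(O)C2=O)C1=O
F5 | step 20 | 4-hydroxy-2-[13-(2,6-diformyl-3,5-dihydroxy-4-methylphenyl)tridecyl]-6-methoxy-5-methylbenzene-1,3-dicarbaldehyde | COc1c(C)c(O)c(C=O)c(CCCCCCCCCCCCCc2c(C=O)c(O)c(C)c(O)c2C=O)c1C=O
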